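1. Target 19 ⇐ diol 18 ⇐ tricyclic dienone 17: the C8 isovalerate and the cis C7/C8 diol come last, the diol by osmylation anti to the C9 angelate (longipinane locants C1–C11 are used throughout).
2. 17 ⇐ 15 (bond C3–C4): the cyclohexenone ring is closed last, by a C4 cyclobutyl radical that is released from a C4–O bond absent from the target and adds 6-endo to C3 of a but-2-ynoyl group on C11.
3. 15 ⇐ 12: the seven-membered ring is made before that by ring-closing metathesis (C7=C8) of a cis-1,3-divinylcyclobutane; C9 is set by CBS reduction, which also resolves the racemate.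
4. Cyclobutane 8 ⇐ 3 + 7: formal [2+2] (Mukaiyama–Michael/aldol) of a silyl enol ether with a mesaconate half-thioester; the enol-ether oxygen is the temporary C4–O bond. Ring order: cyclobutane, cycloheptene, cyclohexenone.
5. Feature that makes the key step possible: in bicyclo[4.1.1]octene 15 the C6–C9 bridge across C5/C10 locks the pucker of the cyclobutane C4–C5–C11–C10, so C4 and the acyl group on C11 sit cis-1,3 on the open face; C4 is γ to the C1 carbonyl and C4/C11 become bridgeheads, so the radical can only close onto C3 and the enone can only be C2=C3.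

Key step: step 13

Remark 1: locants in names and text are those of the target skeleton: C1 ketone, C2=C3 (CH3 on C3), C4 and C11 cyclobutane CH, C5 cyclobutane CH next to C6 (CMe2), C7 (OH), C8 (O-isovaleryl), C9 (O-angeloyl), C10 quaternary (CH3).
Remark 2: 8 and 9 are racemic (the SMILES show the enantiomer that is carried on); absolute configuration is fixed in step 7 by reagent-controlled reduction and separation of diastereomers, so at most half of the material continues.
Remark 3: the C4 configuration drawn for 8–16 (silyloxy trans to the C5 side chain) is the expected one but is immaterial, because C4 becomes a planar radical in step 13.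

Step 1
Reactants: 1 methyl 3,3-dimethylpent-4-enoate
Product: 2 3,3-dimethylpent-4-enal
Conditions: i-Bu2AlH (1.05 equiv), CH2Cl2, −78 °C; Rochelle salt work-up
Reagents that add atoms: none
Why: half-reduction of a methyl ester through the tetrahedral aluminium hemiacetal that is stable at −78 °C (DIBAL reduction); no stereocentre.

Step 2
Reactants: 2 3,3-dimethylpent-4-enal
Product: 3 tert-butyl{[(1Z)-3,3-dimethylpenta-1,4-dien-1-yl]oxy}dimethylsilane (Z/E mixture, Z shown)
Conditions: TBSOTf, Et3N, CH2Cl2, 0 °C to rt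
Reagents that add atoms: tert-butyldimethylsilyl trifluoromethanesulfonate, CC(C)(C)[Si](C)(C)OS(=O)(=O)C(F)(F)F
Why: soft enolisation and O-silylation of an aldehyde with only one enolisable position; the enol-ether geometry does not matter because C4 is stereoablated later.

Step 3
Reactants: 4 mesaconic acid
Product: 5 (2E)-4-methoxy-2-methyl-4-oxobut-2-enoic acid
Conditions: MeOH, AcCl (cat.), 0 °C to rt, stopped at the mono-ester
Reagents that add atoms: methanol, CO
Why: Fischer esterification should be faster at the unhindered CH-side carboxyl than at the carboxyl flanked by the α-methyl group, giving the C1-side mono-ester; E geometry untouched.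

Step 4
Reactants: 5 (2E)-4-methoxy-2-methyl-4-oxobut-2-enoic acid
Product: 7 methyl (2E)-4-(ethylsulfanyl)-3-methyl-4-oxobut-2-enoate, via acid chloride 6 (not isolated)
Conditions: (COCl)2, DMF (cat.), CH2Cl2, 0 °C to rt; evaporate; EtSSiMe3, CH2Cl2, 0 °C to rt
Reagents that add atoms: (ethylsulfanyl)trimethylsilane, CCS[Si](C)(C)C; oxalyl chloride, ClC(=O)C(=O)Cl (chlorine of 6 only)
Why: acid chloride formation followed by base-free S-acylation of a silyl sulfide, which avoids thia-Michael addition to the fumarate-type olefin and keeps the E geometry.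

Step 5
Reactants: 3 tert-butyl{[(1Z)-3,3-dimethylpenta-1,4-dien-1-yl]oxy}dimethylsilane; 7 methyl (2E)-4-(ethylsulfanyl)-3-methyl-4-oxobut-2-enoate
Product: 8 rac-methyl 3-{[tert-butyl(dimethyl)silyl]oxy}-4-[(ethylsulfanyl)carbonyl]-4-methyl-2-(2-methylbut-3-en-2-yl)cyclobutane-1-carboxylate
Conditions: Tf2NH (2 mol%), CH2Cl2, −78 to −20 °C; Et3N quench
Reagents that add atoms: none
Why: silyl-triflimide-catalysed formal [2+2] of a silyl enol ether with an unsaturated (thio)ester (Mukaiyama–Michael addition of C5 to the unsubstituted C11, then aldol closure of the C10 silyl ketene thioacetal onto the C4 oxocarbenium ion), in which the E olefin of 7 should give trans C1/C9 carbonyls and the reversible closure the array with the C5 side chain trans to the C11 ester and the silyloxy group trans to the side chain.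

Step 6
Reactants: 8 rac-methyl 3-{[tert-butyl(dimethyl)silyl]oxy}-4-[(ethylsulfanyl)carbonyl]-4-methyl-2-(2-methylbut-3-en-2-yl)cyclobutane-1-carboxylate
Product: 9 rac-methyl 4-acryloyl-3-{[tert-butyl(dimethyl)silyl]oxy}-4-methyl-2-(2-methylbut-3-en-2-yl)cyclobutane-1-carboxylate
Conditions: Bu3SnCH=CH2, Pd2(dba)3 (2.5 mol%), P(2-furyl)3 (10 mol%), CuO2PPh2 (1.5 equiv), THF, 50 °C
Reagents that add atoms: tributyl(ethenyl)stannane, C=C[Sn](CCCC)(CCCC)CCCC
Why: Liebeskind–Srogl ketone synthesis, in which only the thioester undergoes copper-assisted oxidative addition to zerovalent palladium, so the C1 methyl ester and all stereocentres are untouched.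

Step 7
Reactants: 9 rac-methyl 4-acryloyl-3-{[tert-butyl(dimethyl)silyl]oxy}-4-methyl-2-(2-methylbut-3-en-2-yl)cyclobutane-1-carboxylate
Product: 10 methyl 3-{[tert-butyl(dimethyl)silyl]oxy}-4-[(1R)-1-hydroxyprop-2-en-1-yl]-4-methyl-2-(2-methylbut-3-en-2-yl)cyclobutane-1-carboxylate (single enantiomer)
Conditions: (S)-2-methyl-CBS-oxazaborolidine (0.5 equiv), catecholborane (2 equiv), toluene, −78 °C; MeOH then aq. NaOH; chromatographic separation of the two diastereomers
Reagents that add atoms: none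
Why: Corey–Bakshi–Shibata reduction under reagent control (quaternary C10 as the large group, vinyl as the small one) should set C9 with the same sense in both enantiomers of 9, so the two products are diastereomers and separation gives 10 as one enantiomer.

Step 8
Reactants: 10 methyl 3-{[tert-butyl(dimethyl)silyl]oxy}-4-[(1R)-1-hydroxyprop-2-en-1-yl]-4-methyl-2-(2-methylbut-3-en-2-yl)cyclobutane-1-carboxylate
Product: 11 3-{[tert-butyl(dimethyl)silyl]oxy}-4-[(1R)-1-hydroxyprop-2-en-1-yl]-N-methoxy-N,4-dimethyl-2-(2-methylbut-3-en-2-yl)cyclobutane-1-carboxamide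
Conditions: MeNHOMe·HCl (3 equiv), i-PrMgCl (7 equiv), THF, −20 to 0 °C
Reagents that add atoms: N,O-dimethylhydroxylamine hydrochloride, CNOC.Cl
Why: aminolysis of the methyl ester by the magnesium amide gives the Weinreb amide while the C9 alkoxide is inert, and the epimerisable C11 already has the thermodynamic configuration (C1 trans to both neighbouring ring substituents).

Step 9
Reactants: 11 3-{[tert-butyl(dimethyl)silyl]oxy}-4-[(1R)-1-hydroxyprop-2-en-1-yl]-N-methoxy-N,4-dimethyl-2-(2-methylbut-3-en-2-yl)cyclobutane-1-carboxamide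
Product: 12 (1R)-1-{2-{[tert-butyl(dimethyl)silyl]oxy}-4-[methoxy(methyl)carbamoyl]-1-methyl-3-(2-methylbut-3-en-2-yl)cyclobutyl}prop-2-en-1-yl (2Z)-2-methylbut-2-enoate
Conditions: angelic acid, 2,4,6-trichlorobenzoyl chloride, Et3N, toluene, rt; then 11, 80 °C (no DMAP)
Reagents that add atoms: angelic acid, C/C=C(/C)C(=O)O
Why: Yamaguchi-type mixed-anhydride esterification without nucleophilic catalyst acylates hindered secondary alcohols with angelic acid without Z-to-E isomerisation; O-acylation retains C9.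

Step 10
Reactants: 12 (1R)-1-{2-{[tert-butyl(dimethyl)silyl]oxy}-4-[methoxy(methyl)carbamoyl]-1-methyl-3-(2-methylbut-3-en-2-yl)cyclobutyl}prop-2-en-1-yl (2Z)-2-methylbut-2-enoate
Product: 13 8-{[tert-butyl(dimethyl)silyl]oxy}-7-[methoxy(methyl)carbamoyl]-1,5,5-trimethylbicyclo[4.1.1]oct-3-en-2-yl (2Z)-2-methylbut-2-enoate
Conditions: second-generation Hoveyda–Grubbs catalyst (10 mol%), toluene (2 mM), 90 °C, argon sparge
Reagents that add atoms: none
Why: ring-closing metathesis of the two cis-1,3 vinyl arms, driven by loss of ethylene, gives the cis C7=C8 olefin of the bridged cycloheptene while the trisubstituted angelate olefin stays inert; no stereocentre is formed.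

Step 11
Reactants: 13 8-{[tert-butyl(dimethyl)silyl]oxy}-7-[methoxy(methyl)carbamoyl]-1,5,5-trimethylbicyclo[4.1.1]oct-3-en-2-yl (2Z)-2-methylbut-2-enoate
Product: 14 7-(but-2-ynoyl)-8-{[tert-butyl(dimethyl)silyl]oxy}-1,5,5-trimethylbicyclo[4.1.1]oct-3-en-2-yl (2Z)-2-methylbut-2-enoate
Conditions: CH3C≡CMgBr (1.5 equiv), THF, −78 to −20 °C; aq. NH4Cl
Reagents that add atoms: prop-1-yn-1-ylmagnesium bromide, CC#C[Mg]Br
Why: Weinreb ketone synthesis, in which the magnesium chelate stops at the ketone stage and the chelating amide reacts much faster than the hindered angelate ester.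

Step 12
Reactants: 14 7-(but-2-ynoyl)-8-{[tert-butyl(dimethyl)silyl]oxy}-1,5,5-trimethylbicyclo[4.1.1]oct-3-en-2-yl (2Z)-2-methylbut-2-enoate
Product: 15 7-(but-2-ynoyl)-8-hydroxy-1,5,5-trimethylbicyclo[4.1.1]oct-3-en-2-yl (2Z)-2-methylbut-2-enoate
Conditions: HF·pyridine, pyridine, THF, 0 °C to rt
Reagents that add atoms: none
Why: buffered fluoride cleavage of the secondary silyl ether, mild enough to leave the ynone, the allylic angelate and the epimerisable C11 unchanged.

Step 13
Reactants: 15 7-(but-2-ynoyl)-8-hydroxy-1,5,5-trimethylbicyclo[4.1.1]oct-3-en-2-yl (2Z)-2-methylbut-2-enoate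
Product: 17 (4R,5S,9R,10R,11R)-1-oxolongipina-2,7-dien-9-yl (2Z)-2-methylbut-2-enoate, via benzoxazoline adduct 16 (not isolated)
Conditions: 5,7-di-tert-butyl-3-phenyl-1,3-benzoxazol-3-ium tetrafluoroborate (1.2 equiv), pyridine (1.2 equiv), MTBE, rt; then [Ir(ppy)2(dtbbpy)]PF6 (2 mol%), NaOAc, DMSO–MTBE (5 mM), 450 nm LEDs, rt
Reagents that add atoms: 5,7-di-tert-butyl-3-phenyl-1,3-benzoxazol-3-ium tetrafluoroborate, CC(C)(C)c1cc(C(C)(C)C)c2OC=[N+](c3ccccc3)c2c1.F[B-](F)(F)F (atoms of 16 only)
Why: Proposed new method: adduct 16 should be oxidised by the excited iridium photocatalyst, lose its aminal proton and fragment by β-scission to the benzoxazolone and the secondary cyclobutyl radical at C4, which adds to C3 of the ynone held over it; the α-keto vinyl radical is then reduced by the reduced photocatalyst and protonated to the enone, so the step is redox-neutral and needs no tin or silane that could isomerise the angelate. The closest known reaction types are the photoredox deoxygenative conjugate (Giese) addition of benzoxazolium-activated alcohols and 6-endo-dig radical cyclisations onto ynones; what is new is their intramolecular use to close a bridged ring. The ring C1–C2–C3–C4–C5–C11 (and with it the bicyclo[3.1.1]heptenone) closes in the 6-endo-dig mode, favoured over 5-exo attack at C2 by polarity (nucleophilic radical to the β-carbon) and by the higher strain of the bicyclo[2.1.1]hexane alternative. The only new stereocentre, C4, is controlled by the tether: the radical is planar and C3 can only arrive on the face that carries the C11 acyl group, so the C4 configuration of 15 is irrelevant. The step needs cyclisation to outrun reduction of the radical, which the bicyclo[4.1.1]octene secures by holding the C11 acyl chain and the C4 orbital cis-1,3 on the open face, while β-scission to a bridgehead olefin is excluded by Bredt's rule.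

Step 14
Reactants: 17 (4R,5S,9R,10R,11R)-1-oxolongipina-2,7-dien-9-yl (2Z)-2-methylbut-2-enoate
Product: 18 (4R,5S,7S,8S,9S,10R,11R)-7,8-dihydroxy-1-oxolongipin-2-en-9-yl (2Z)-2-methylbut-2-enoate
Conditions: OsO4 (5 mol%), NMO (1.5 equiv), acetone–H2O, 0 °C to rt
Reagents that add atoms: osmium tetroxide (catalytic oxygen carrier), O=[Os](=O)(=O)=O; N-methylmorpholine N-oxide, C[N+]1([O-])CCOCC1; water, O
Why: Upjohn syn-dihydroxylation of the only electron-rich cis-disubstituted olefin (the enone and angelate olefins are electron-poor and trisubstituted), on the face anti to the allylic C9 ester oxygen, which places the C7 and C8 hydroxyls cis to each other and trans to O9.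

Step 15
Reactants: 18 (4R,5S,7S,8S,9S,10R,11R)-7,8-dihydroxy-1-oxolongipin-2-en-9-yl (2Z)-2-methylbut-2-enoate
Product: 19 (4R,5S,7S,8S,9S,10R,11R)-7-hydroxy-8-(3-methylbutanoyloxy)-1-oxolongipin-2-en-9-yl (2Z)-2-methylbut-2-enoate (CNP0251293.1)
Conditions: 3-methylbutanoyl chloride (1.1 equiv), pyridine, CH2Cl2, −40 to 0 °C
Reagents that add atoms: 3-methylbutanoyl chloride, CC(C)CC(=O)Cl
Why: kinetic site-selective O-acylation, since the C8 hydroxyl lies between two CH carbons whereas the C7 hydroxyl is neopentylic next to the quaternary C6, and the low temperature suppresses 8-to-7 acyl migration.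

Compound list
1 | methyl 3,3-dimethylpent-4-enoate | C=CC(C)(C)CC(=O)OC | starting material
2 | 3,3-dimethylpent-4-enal | C=CC(C)(C)CC=O | intermediate
3 | tert-butyl{[(1Z)-3,3-dimethylpenta-1,4-dien-1-yl]oxy}dimethylsilane (Z/E mixture, Z shown) | C=CC(C)(C)/C=C\O[Si](C)(C)C(C)(C)C | intermediate
4 | mesaconic acid, (2E)-2-methylbut-2-enedioic acid | OC(=O)/C(C)=C/C(=O)O | starting material
5 | (2E)-4-methoxy-2-methyl-4-oxobut-2-enoic acid | OC(=O)/C(C)=C/C(=O)OC | intermediate
6 | methyl (2E)-4-chloro-3-methyl-4-oxobut-2-enoate (not isolated) | ClC(=O)/C(C)=C/C(=O)OC | intermediate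
7 | methyl (2E)-4-(ethylsulfanyl)-3-methyl-4-oxobut-2-enoate | CCSC(=O)/C(C)=C/C(=O)OC | intermediate
8 | rac-methyl 3-{[tert-butyl(dimethyl)silyl]oxy}-4-[(ethylsulfanyl)carbonyl]-4-methyl-2-(2-methylbut-3-en-2-yl)cyclobutane-1-carboxylate (ring C1, C2, C3, C4 = C11, C5, C4, C10; CO2Me trans to COSEt and to the side chain, silyloxy trans to the side chain) | CCSC(=O)[C@@]1(C)[C@H](C(=O)OC)[C@@H](C(C)(C)C=C)[C@@H]1O[Si](C)(C)C(C)(C)C | intermediate
9 | rac-methyl 4-acryloyl-3-{[tert-butyl(dimethyl)silyl]oxy}-4-methyl-2-(2-methylbut-3-en-2-yl)cyclobutane-1-carboxylate (relative configuration as 8) | C=CC(=O)[C@@]1(C)[C@H](C(=O)OC)[C@@H](C(C)(C)C=C)[C@@H]1O[Si](C)(C)C(C)(C)C | intermediate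
10 | methyl 3-{[tert-butyl(dimethyl)silyl]oxy}-4-[(1R)-1-hydroxyprop-2-en-1-yl]-4-methyl-2-(2-methylbut-3-en-2-yl)cyclobutane-1-carboxylate (single enantiomer, ring configuration as in the SMILES) | O[C@H](C=C)[C@@]1(C)[C@H](C(=O)OC)[C@@H](C(C)(C)C=C)[C@@H]1O[Si](C)(C)C(C)(C)C | intermediate
11 | 3-{[tert-butyl(dimethyl)silyl]oxy}-4-[(1R)-1-hydroxyprop-2-en-1-yl]-N-methoxy-N,4-dimethyl-2-(2-methylbut-3-en-2-yl)cyclobutane-1-carboxamide | O[C@H](C=C)[C@@]1(C)[C@H](C(=O)N(C)OC)[C@@H](C(C)(C)C=C)[C@@H]1O[Si](C)(C)C(C)(C)C | intermediate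
12 | (1R)-1-{2-{[tert-butyl(dimethyl)silyl]oxy}-4-[methoxy(methyl)carbamoyl]-1-methyl-3-(2-methylbut-3-en-2-yl)cyclobutyl}prop-2-en-1-yl (2Z)-2-methylbut-2-enoate | C/C=C(/C)C(=O)O[C@H](C=C)[C@@]1(C)[C@H](C(=O)N(C)OC)[C@@H](C(C)(C)C=C)[C@@H]1O[Si](C)(C)C(C)(C)C | intermediate
13 | 8-{[tert-butyl(dimethyl)silyl]oxy}-7-[methoxy(methyl)carbamoyl]-1,5,5-trimethylbicyclo[4.1.1]oct-3-en-2-yl (2Z)-2-methylbut-2-enoate (bicyclic C1, C2, C5, C6, C7, C8 = C10, C9, C6, C5, C11, C4; C7 and C8 substituents both anti to the four-carbon bridge, C2 oxygen on the C7 side) | C/C=C(/C)C(=O)O[C@@H]1C=CC(C)(C)[C@@H]2[C@@H](C(=O)N(C)OC)[C@@]1(C)[C@H]2O[Si](C)(C)C(C)(C)C | intermediate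
14 | 7-(but-2-ynoyl)-8-{[tert-butyl(dimethyl)silyl]oxy}-1,5,5-trimethylbicyclo[4.1.1]oct-3-en-2-yl (2Z)-2-methylbut-2-enoate | C/C=C(/C)C(=O)O[C@@H]1C=CC(C)(C)[C@@H]2[C@@H](C(=O)C#CC)[C@@]1(C)[C@H]2O[Si](C)(C)C(C)(C)C | intermediate
15 | 7-(but-2-ynoyl)-8-hydroxy-1,5,5-trimethylbicyclo[4.1.1]oct-3-en-2-yl (2Z)-2-methylbut-2-enoate | C/C=C(/C)C(=O)O[C@@H]1C=CC(C)(C)[C@@H]2[C@@H](C(=O)C#CC)[C@@]1(C)[C@H]2O | intermediate
16 | 7-(but-2-ynoyl)-8-[(5,7-di-tert-butyl-3-phenyl-2,3-dihydro-1,3-benzoxazol-2-yl)oxy]-1,5,5-trimethylbicyclo[4.1.1]oct-3-en-2-yl (2Z)-2-methylbut-2-enoate (not isolated; aminal carbon unspecified) | C/C=C(/C)C(=O)O[C@@H]1C=CC(C)(C)[C@@H]2[C@@H](C(=O)C#CC)[C@@]1(C)[C@H]2OC1Oc2c(C(C)(C)C)cc(C(C)(C)C)cc2N1c1ccccc1 | intermediate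
17 | (4R,5S,9R,10R,11R)-1-oxolongipina-2,7-dien-9-yl (2Z)-2-methylbut-2-enoate | C/C=C(/C)C(=O)O[C@@H]1C=CC(C)(C)[C@@H]2[C@H]3C(=O)C=C(C)[C@@H]2[C@@]13C | intermediate
18 | (4R,5S,7S,8S,9S,10R,11R)-7,8-dihydroxy-1-oxolongipin-2-en-9-yl (2Z)-2-methylbut-2-enoate | C/C=C(/C)C(=O)O[C@@H]1[C@@H](O)[C@@H](O)C(C)(C)[C@@H]2[C@H]3C(=O)C=C(C)[C@@H]2[C@@]13C | intermediate
19 | (4R,5S,7S,8S,9S,10R,11R)-7-hydroxy-8-(3-methylbutanoyloxy)-1-oxolongipin-2-en-9-yl (2Z)-2-methylbut-2-enoate, CNP0251293.1 | C/C=C(/C)C(=O)O[C@@H]1[C@@H](OC(=O)CC(C)C)[C@@H](O)C(C)(C)[C@@H]2[C@H]3C(=O)C=C(C)[C@@H]2[C@@]13C | target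

Total step count: 15. Longest linear sequence: 13 steps (from 1 through steps 1, 2 and 5–15; the branch from 4 through steps 3, 4 and 5–15 is equally long).

Steps most likely to fail

Step 13 (proposed new method). The C4 radical may be reduced before it closes onto C3, or C11 may epimerise so that the acyl chain can no longer reach C4. Fallback with known two-electron chemistry, setting out from 15 and returning at 17: oxidation with Dess–Martin periodinane should give the cyclobutanone F1; hydroiodination of the ynone (NaI, AcOH) the (Z)-β-iodoenone F2; intramolecular Nozaki–Hiyama–Kishi addition (CrCl2, cat. NiCl2, DMSO) of the alkenylchromium to the strained C4 ketone forms the same C3–C4 bond and gives the bridgehead carbinol F3; acylation with methyl chlorooxoacetate gives the methyl oxalate F4, and tin hydride deoxygenation of this tertiary oxalate (Bu3SnH, AIBN, toluene, reflux) gives 17.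

Step 10. The two hindered vinyl groups may fail to close the strained bridged cycloheptene and give dimers or recovered diene instead. Fallback, setting out from 9 and returning at 13: the ring is closed earlier on the enone, where C9 is trigonal and carries no allylic ester. Enone–olefin ring-closing metathesis of 9 (same catalyst) gives the bicyclic enone F5; (S)-CBS reduction with separation of the diastereomers gives the allylic alcohol F6; the Weinreb amide F7 is made as in step 8 and angeloylated as in step 9 to give 13.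

Step 5. The cycloaddition may stop at the open-chain Michael adduct or give poor regio- and diastereocontrol with single-point activation of the thioester. Fallback, setting out from 6 and 3 and returning at 8: acylation of lithiated 1,3-oxazolidin-2-one with 6 gives the N-acyl oxazolidinone F8, whose two-point complex with TiCl2(Oi-Pr)2 or Et2AlCl fixes the enoyl geometry and directs the enol ether 3 to C11; the cyclobutane imide F9 is then converted by LiSEt (THF, 0 °C) into thioester 8.

Further compounds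
F1 | step 13 | 7-(but-2-ynoyl)-1,5,5-trimethyl-8-oxobicyclo[4.1.1]oct-3-en-2-yl (2Z)-2-methylbut-2-enoate | C/C=C(/C)C(=O)O[C@@H]1C=CC(C)(C)[C@@H]2[C@@H](C(=O)C#CC)[C@@]1(C)C2=O
F2 | step 13 | 7-[(2Z)-3-iodobut-2-enoyl]-1,5,5-trimethyl-8-oxobicyclo[4.1.1]oct-3-en-2-yl (2Z)-2-methylbut-2-enoate | C/C=C(/C)C(=O)O[C@@H]1C=CC(C)(C)[C@@H]2[C@@H](C(=O)/C=C(/C)I)[C@@]1(C)C2=O
F3 | step 13 | 4-hydroxy-1-oxolongipina-2,7-dien-9-yl (2Z)-2-methylbut-2-enoate | C/C=C(/C)C(=O)O[C@@H]1C=CC(C)(C)[C@@H]2[C@H]3C(=O)C=C(C)[C@]2(O)[C@@]13C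
F4 | step 13 | methyl 9-{[(2Z)-2-methylbut-2-enoyl]oxy}-1-oxolongipina-2,7-dien-4-yl oxalate | C/C=C(/C)C(=O)O[C@@H]1C=CC(C)(C)[C@@H]2[C@H]3C(=O)C=C(C)[C@]2(OC(=O)C(=O)OC)[C@@]13C
F5 | step 10 | rac-methyl 8-{[tert-butyl(dimethyl)silyl]oxy}-1,5,5-trimethyl-2-oxobicyclo[4.1.1]oct-3-ene-7-carboxylate | O=C1C=CC(C)(C)[C@@H]2[C@@H](C(=O)OC)[C@@]1(C)[C@H]2O[Si](C)(C)C(C)(C)C
F6 | step 10 | methyl 8-{[tert-butyl(dimethyl)silyl]oxy}-2-hydroxy-1,5,5-trimethylbicyclo[4.1.1]oct-3-ene-7-carboxylate | O[C@@H]1C=CC(C)(C)[C@@H]2[C@@H](C(=O)OC)[C@@]1(C)[C@H]2O[Si](C)(C)C(C)(C)C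
F7 | step 10 | 8-{[tert-butyl(dimethyl)silyl]oxy}-2-hydroxy-N-methoxy-N,1,5,5-tetramethylbicyclo[4.1.1]oct-3-ene-7-carboxamide | O[C@@H]1C=CC(C)(C)[C@@H]2[C@@H](C(=O)N(C)OC)[C@@]1(C)[C@H]2O[Si](C)(C)C(C)(C)C
F8 | step 5 | methyl (2E)-3-methyl-4-oxo-4-(2-oxo-1,3-oxazolidin-3-yl)but-2-enoate | COC(=O)/C=C(\C)C(=O)N1CCOC1=O
F9 | step 5 | rac-methyl 3-{[tert-butyl(dimethyl)silyl]oxy}-4-methyl-2-(2-methylbut-3-en-2-yl)-4-[(2-oxo-1,3-oxazolidin-3-yl)carbonyl]cyclobutane-1-carboxylate | O=C1OCCN1C(=O)[C@@]1(C)[C@H](C(=O)OC)[C@@H](C(C)(C)C=C)[C@@H]1O[Si](C)(C)C(C)(C)C
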